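The numbers in the tables are simulated from invented constants.

We want to know how strongly the rate of making target, in the flask with 0.2 mol% free catalyst, answers to the catalyst charged once 50% of the substrate has been converted.

all flasks: substrate 10 mM; gas 2.5 mM (held)

| flask | free catalyst | remark |
|---|---|---|
| Monday's | 0.1 mol% | run made earlier |
| Wednesday's | 0.15 mol% | run made earlier |
| flask | 0.2 mol% |  |

- Monday's (time / min: target / %): 0.417: 1.2; 1.33: 5.2; 2.00: 7.6; 3.00: 12.0; 5.00: 19.8; 6.00: 23.5
- Wednesday's (time / min: target / %): 0.500: 2.5; 0.833: 4.2; 1.33: 7.9; 2.00: 11.7; 4.00: 22.1; 6.00: 31.5

(standard deviation of a reading: 0.3 percentage points)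

- at the start none of the gas is in solution

- apparent order in free catalyst when 50% of the substrate are converted (percent change of the rate of making target for one percent more free catalyst charged)

Counting target as substrate gone, Monday's run gives 44.6 min⁻¹ and Wednesday's run 42.0 min⁻¹ for the clock per catalyst: minus the logarithm of the fraction of substrate left, divided by the time and by the fraction of catalyst charged.

Two extremes can be solved in the head. At order 1 the flask keeps Wednesday's clock per catalyst, so it reaches 50% at 8.25 min. At order zero, with gas crossing into solution as the rate-limiting step, extra catalyst adds nothing to the time, so the flask needs 11.0 min.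

Wednesday's clock is lower than Monday's, but higher than the 29.8 min⁻¹ of the gas extreme. So the two runs read as order 0.851, a reading that carries a scatter of 0.3 percentage points on each point. Conversion at 50% is further on than at those readings, so we lean from there towards 1, and our own estimate puts the flask's time between 8.60 min, at the order read, and 8.25 min, at order 1.

The forecast, from the same runs, is 0.85, "an estimate rather than a firm value".

The flask gives 1.1.

    reagent + catalyst intermediate A → catalyst intermediate B (k = 4000 M⁻¹ s⁻¹)
    substrate + free catalyst ⇌ catalyst intermediate A (K = 160 M⁻¹, k = 130 M⁻¹ s⁻¹)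
    catalyst intermediate A → spent catalyst (k = 0.00580 s⁻¹)
    catalyst intermediate C → free catalyst + target (k = 7.80 s⁻¹)
    catalyst intermediate B ⇌ released group + catalyst intermediate C (K = 0.00940 M, k = 97.0 s⁻¹)
    gas ⇌ reagent, rate k6*(csat - [reagent]) (kL = 0.0150 s⁻¹)

That stands above order 1 and above the forecast by a factor of 1.32. The flask holds a form that the number does not show: spent catalyst, 31.2% of the catalyst charged at 10.0 min. The flask reaches 50% at 8.20 min, so its clock per catalyst is 42.3 min⁻¹, beside the 42.0 min⁻¹ read from Wednesday's run at 6.00 min.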